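**Retrosynthetic overview**

1. Target ⇒ (global fluoride desilylation) fully silylated precursor ⇒ cut between C5 of ring B (the left-hand 1-alkyl-2-oxy-3-methoxyphenyl ring; ring A is its guaiacyl partner) and the exocyclic CH2 on lactone C3. The two halves are an unfunctionalised arene C–H (left half, diol tied as a silylene) and a right-half α-methylene-γ-butyrolactone, united in one pot by iridium C–H borylation, rhodium 1,4-arylation and C3 epimerisation (net hydroarylation).
2. Enabling features: ring B is 1,2,3-trisubstituted, so C5 (para to its phenol oxygen) is the only aromatic C–H of the left half flanked by two C–H and is selected sterically; the CH2 is β to the lactone C2 carbonyl, so C3=CH2 is a Michael acceptor, and C3 is α-acidic and equilibrates trans to the fixed C4 centre.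
3. α-Methylene lactone ⇐ decarboxylative methylenation ⇐ copper-catalysed opening of a cyclopropane-fused lactone (from (R)-epichlorohydrin and dibenzyl malonate; fixes C4) by the Grignard reagent of the 5-bromo-dihydrobenzofuran.
4. Both diarylpropanediol units ⇐ magnesium-catalysed oxazolidinone anti-aldol of arylacetyl imides (antipodal auxiliaries, both acids from 2-allyl-6-methoxyphenol) with silylated vanillin; the right-hand one is closed by acid to the trans-dihydrobenzofuran.
5. Ring order: dihydrobenzofuran (step 14), cyclopropane-fused lactone (step 16), opened to the butyrolactone (step 17); a temporary dioxasilinane ring on the left diol (step 7) is removed in the last step.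

Key step: step 19

Remark: the target is read as the (3R,4R)-trans lactone carrying a (2S,3R)-trans dihydrobenzofuran and a (1S,2S)-1,2-diarylpropane-1,3-diol; CIP descriptors of some intermediates differ through priority changes only.

**Left half**

Step 1
Reactants: 1 2-allyl-6-methoxyphenol
Product: 2 (2-allyl-6-methoxyphenoxy)triisopropylsilane
Conditions: i-Pr3SiCl, imidazole, DMAP (cat.), DMF, 40 °C
Reagents that add atoms: triisopropylsilyl chloride, CC(C)[Si](Cl)(C(C)C)C(C)C
Why: Imidazole-promoted silyl ether formation masks the hindered phenol with a bulky, fluoride-labile group that survives all later steps and shields the neighbouring ring positions.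

Step 2
Reactants: 2 (2-allyl-6-methoxyphenoxy)triisopropylsilane
Product: 4 left arylacetic acid (2-[3-methoxy-2-(triisopropylsilyloxy)phenyl]acetic acid), via arylacetaldehyde 3 (not isolated)
Conditions: O3, CH2Cl2, −78 °C; PPh3; then NaClO2, NaH2PO4, 2-methyl-2-butene, t-BuOH/H2O, 0 °C to rt
Reagents that add atoms: ozone, [O-][O+]=O; sodium chlorite, [Na+].[O-]Cl=O
Why: Ozonolysis of the terminal alkene (much faster than attack on the arene) followed by Pinnick oxidation of the arylacetaldehyde should give the arylacetic acid with the silyl ether intact.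

Step 3
Reactants: 4 left arylacetic acid; 5 (S)-4-benzyl-1,3-oxazolidin-2-one
Product: 7 left imide ((S)-4-benzyl-3-{2-[3-methoxy-2-(triisopropylsilyloxy)phenyl]acetyl}-1,3-oxazolidin-2-one), via mixed pivalic anhydride 6 (not isolated)
Conditions: t-BuCOCl, Et3N, THF, −20 °C; then 5, LiCl, rt
Reagents that add atoms: none
Why: Mixed-anhydride N-acylation of the oxazolidinone (LiCl/Et3N protocol) occurs at the less hindered arylacetyl carbonyl of 6 and installs the auxiliary.

Step 4
Reactants: 8 vanillin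
Product: 9 3-methoxy-4-(triisopropylsilyloxy)benzaldehyde
Conditions: i-Pr3SiCl, imidazole, DMF, rt
Reagents that add atoms: triisopropylsilyl chloride, CC(C)[Si](Cl)(C(C)C)C(C)C
Why: Standard phenol silylation gives a non-enolisable aldehyde whose bulky silyl ether later blocks the ring A C–H next to oxygen.

Step 5
Reactants: 7 left imide; 9 3-methoxy-4-(triisopropylsilyloxy)benzaldehyde
Product: 11 left anti-aldol adduct ((S)-4-benzyl-3-{(2R,3S)-3-hydroxy-3-[3-methoxy-4-(triisopropylsilyloxy)phenyl]-2-[3-methoxy-2-(triisopropylsilyloxy)phenyl]propanoyl}-1,3-oxazolidin-2-one), via trimethylsilyl ether of the aldol 10 (not isolated)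
Conditions: MgCl2 (0.2 equiv), Et3N, Me3SiCl, EtOAc, 23 °C; then CF3CO2H (cat.), MeOH
Reagents that add atoms: none
Why: Magnesium-halide-catalysed oxazolidinone anti-aldol with a non-enolisable aromatic aldehyde: the chelated (Z)-magnesium enolate is attacked on the face opposite the auxiliary benzyl group through a boat-like transition state while silylation of the aldolate blocks retro-aldol, setting acyl C2 as R and C3 as S (anti; the future diol C2 and C1).

Step 6
Reactants: 11 left anti-aldol adduct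
Product: 12 left diol ((1S,2S)-1-[3-methoxy-4-(triisopropylsilyloxy)phenyl]-2-[3-methoxy-2-(triisopropylsilyloxy)phenyl]propane-1,3-diol)
Conditions: LiBH4, MeOH (1 equiv), THF, 0 °C
Reagents that add atoms: none
Why: LiBH4 reduces the activated exocyclic imide carbonyl (reductive auxiliary removal) to the primary alcohol without touching the silyl ethers or the two stereocentres.

Step 7
Reactants: 12 left diol
Product: 13 left silylene ((4S,5S)-2,2-di-tert-butyl-4-[3-methoxy-4-(triisopropylsilyloxy)phenyl]-5-[3-methoxy-2-(triisopropylsilyloxy)phenyl]-1,3,2-dioxasilinane)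
Conditions: t-Bu2Si(OTf)2, 2,6-lutidine, CH2Cl2, 0 °C to rt
Reagents that add atoms: di-tert-butylsilyl bis(trifluoromethanesulfonate), CC(C)(C)[Si](OS(=O)(=O)C(F)(F)F)(OS(=O)(=O)C(F)(F)F)C(C)(C)C
Why: Silylene formation on the 1,3-diol gives a six-membered dioxasilinane, a temporary ring that removes the O–H bonds before borylation and is cleaved by fluoride at the end.

**Right half**

Step 8
Reactants: 1 2-allyl-6-methoxyphenol
Product: 14 2-allyl-4-bromo-6-methoxyphenol
Conditions: NBS, MeCN, −10 °C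
Reagents that add atoms: N-bromosuccinimide, BrN1C(=O)CCC1=O
Why: Electrophilic aromatic bromination of the phenol goes para to OH because both ortho positions are occupied, and should be much faster at low temperature than attack on the allyl group.

Step 9
Reactants: 14 2-allyl-4-bromo-6-methoxyphenol
Product: 15 1-allyl-5-bromo-3-methoxy-2-(methoxymethoxy)benzene
Conditions: MeOCH2Cl, i-Pr2NEt, CH2Cl2, 0 °C to rt
Reagents that add atoms: chloromethyl methyl ether, COCCl
Why: O-Alkylation to the MOM acetal gives an acid-labile group so that this phenol alone can be released in step 14.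

Step 10
Reactants: 15 1-allyl-5-bromo-3-methoxy-2-(methoxymethoxy)benzene
Product: 17 right arylacetic acid (2-[5-bromo-3-methoxy-2-(methoxymethoxy)phenyl]acetic acid), via arylacetaldehyde 16 (not isolated)
Conditions: O3, CH2Cl2, −78 °C; PPh3; then NaClO2, NaH2PO4, 2-methyl-2-butene, t-BuOH/H2O, 0 °C to rt
Reagents that add atoms: ozone, [O-][O+]=O; sodium chlorite, [Na+].[O-]Cl=O
Why: Same ozonolysis and Pinnick oxidation as in step 2; the aryl bromide and the MOM ether are inert to both oxidants.

Step 11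
Reactants: 17 right arylacetic acid; 18 (R)-4-benzyl-1,3-oxazolidin-2-one
Product: 20 right imide ((R)-4-benzyl-3-{2-[5-bromo-3-methoxy-2-(methoxymethoxy)phenyl]acetyl}-1,3-oxazolidin-2-one), via mixed pivalic anhydride 19 (not isolated)
Conditions: t-BuCOCl, Et3N, THF, −20 °C; then 18, LiCl, rt
Reagents that add atoms: none
Why: Same mixed-anhydride N-acylation as in step 3, now with the antipodal auxiliary.

Step 12
Reactants: 20 right imide; 9 3-methoxy-4-(triisopropylsilyloxy)benzaldehyde
Product: 22 right anti-aldol adduct ((R)-4-benzyl-3-{(2S,3R)-2-[5-bromo-3-methoxy-2-(methoxymethoxy)phenyl]-3-hydroxy-3-[3-methoxy-4-(triisopropylsilyloxy)phenyl]propanoyl}-1,3-oxazolidin-2-one), via trimethylsilyl ether of the aldol 21 (not isolated)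
Conditions: MgCl2 (0.2 equiv), Et3N, Me3SiCl, EtOAc, 23 °C; then CF3CO2H (cat.), MeOH
Reagents that add atoms: none
Why: Same magnesium-halide-catalysed anti-aldol as in step 5 in the mirror-image sense, setting acyl C2 as S (the future benzofuran C3) and C3 as R; only the C2 configuration has to survive, since the carbinol centre is rewritten in step 14.

Step 13
Reactants: 22 right anti-aldol adduct
Product: 23 right diol ((1R,2R)-2-[5-bromo-3-methoxy-2-(methoxymethoxy)phenyl]-1-[3-methoxy-4-(triisopropylsilyloxy)phenyl]propane-1,3-diol)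
Conditions: LiBH4, MeOH (1 equiv), THF, 0 °C
Reagents that add atoms: none
Why: Reductive auxiliary removal as in step 6 gives the diol and returns the auxiliary.

Step 14
Reactants: 23 right diol
Product: 25 dihydrobenzofuran alcohol ({(2S,3R)-5-bromo-7-methoxy-2-[3-methoxy-4-(triisopropylsilyloxy)phenyl]-2,3-dihydro-1-benzofuran-3-yl}methanol), via free phenol triol 24 (not isolated)
Conditions: TsOH·H2O (0.2 equiv), MeOH/CH2Cl2, 40 °C
Reagents that add atoms: none
Why: Acid-catalysed transacetalisation removes the MOM group and the same acid ionises the electron-rich benzylic alcohol, whose cation (or its invertive displacement) is captured 5-exo by the liberated phenol anti to the adjacent hydroxymethyl group, closing the dihydrobenzofuran as the trans (2S,3R) isomer under control of C3 (cyclodehydration of a 2-(2-hydroxyaryl)-1-arylpropane-1,3-diol).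

Step 15
Reactants: 25 dihydrobenzofuran alcohol
Product: 26 silylated aryl bromide (tert-butyl({(2S,3R)-5-bromo-7-methoxy-2-[3-methoxy-4-(triisopropylsilyloxy)phenyl]-2,3-dihydro-1-benzofuran-3-yl}methoxy)dimethylsilane)
Conditions: t-BuMe2SiCl, imidazole, DMF, rt
Reagents that add atoms: tert-butyldimethylsilyl chloride, CC(C)(C)[Si](C)(C)Cl
Why: Silylation of the only remaining hydroxyl protects it from the Grignard and enolate chemistry that follows.

Step 16
Reactants: 27 (R)-epichlorohydrin; 28 dibenzyl malonate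
Product: 29 benzyl (1R,5R)-2-oxo-3-oxabicyclo[3.1.0]hexane-1-carboxylate (same spatial arrangement as the (1S,5R) ethyl ester)
Conditions: NaH (1.1 equiv), THF, 0 °C to 65 °C
Reagents that add atoms: none
Why: Malonate double alkylation by epichlorohydrin (epoxide opening at CH2, reclosure to the transposed epoxide, 3-exo-tet cyclopropanation with inversion, then lactonisation with loss of benzyl alcohol), the benzyl-ester version of the established diethyl malonate process, converts the epichlorohydrin stereocentre into C5 (R), the future lactone C4.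

Step 17
Reactants: 26 silylated aryl bromide; 29 benzyl (1R,5R)-2-oxo-3-oxabicyclo[3.1.0]hexane-1-carboxylate
Product: 31 lactone benzyl ester (benzyl (4R)-4-({(2S,3R)-3-{[(tert-butyldimethylsilyl)oxy]methyl}-7-methoxy-2-[3-methoxy-4-(triisopropylsilyloxy)phenyl]-2,3-dihydro-1-benzofuran-5-yl}methyl)-2-oxooxolane-3-carboxylate; C3 epimers), via arylmagnesium bromide 30 (not isolated)
Conditions: Mg turnings, LiCl, THF, 25 °C; then CuI (0.2 equiv), 29, −40 to 0 °C; aqueous quench
Reagents that add atoms: none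
Why: LiCl-assisted magnesium insertion gives the aryl Grignard reagent, whose copper-catalysed homoconjugate addition to the doubly activated cyclopropane CH2 (cleaving the bond to the malonate-type carbon) forms the right-hand aryl–CH2 bond and the butyrolactone with C4 (R) untouched, C3 being an inconsequential epimeric centre.

Step 18
Reactants: 31 lactone benzyl ester
Product: 33 α-methylene lactone ((4R)-4-({(2S,3R)-3-{[(tert-butyldimethylsilyl)oxy]methyl}-7-methoxy-2-[3-methoxy-4-(triisopropylsilyloxy)phenyl]-2,3-dihydro-1-benzofuran-5-yl}methyl)-3-methylideneoxolan-2-one), via carboxy lactone 32 (not isolated)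
Conditions: H2 (1 atm), 10% Pd/C, EtOAc, rt; filter; then (CH2O)n, Et2NH, EtOAc, 70 °C
Reagents that add atoms: formaldehyde (as paraformaldehyde), C=O
Why: Hydrogenolysis unmasks the malonic-type acid under neutral conditions, and the Mannich reaction with formaldehyde and diethylamine followed by decarboxylative elimination (classical α-methylenation of α-carboxy lactones) should give the exocyclic enoate without disturbing C4.

**Union and end game**

Step 19
Reactants: 13 left silylene; 33 α-methylene lactone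
Product: 36 silylated coupled lactone ((3R,4R)-3-({3-[(4S,5S)-2,2-di-tert-butyl-4-[3-methoxy-4-(triisopropylsilyloxy)phenyl]-1,3,2-dioxasilinan-5-yl]-5-methoxy-4-(triisopropylsilyloxy)phenyl}methyl)-4-({(2S,3R)-3-{[(tert-butyldimethylsilyl)oxy]methyl}-7-methoxy-2-[3-methoxy-4-(triisopropylsilyloxy)phenyl]-2,3-dihydro-1-benzofuran-5-yl}methyl)oxolan-2-one), via ring B pinacol boronate 34 (not isolated), via C3 epimer mixture 35 (not isolated)
Conditions: [Ir(OMe)(cod)]2 (1.5 mol %), 4,4′-di-tert-butyl-2,2′-bipyridine (3 mol %), B2pin2 (0.6 equiv), THF, 80 °C; then 33, [Rh(OH)(cod)]2 (3 mol %), K3PO4, dioxane/H2O (10:1), 50 °C; then evaporate, DBU, toluene, 60 °C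
Reagents that add atoms: none
Why: The iridium tris(boryl)/bipyridine catalyst borylates the least hindered aromatic C–H, which in 13 is C5 of ring B (the only C–H without an ortho substituent, para to the silylated phenol oxygen), giving 34; transmetalation to the rhodium hydroxide gives an aryl–rhodium species that carbometalates the exocyclic C3=CH2 of 33 in a 1,4-sense, and the oxa-π-allyl rhodium enolate is protonated by water, so that arene C–H and alkene are joined in a net hydroarylation. The closest known reaction types are one-pot iridium C–H borylation/rhodium 1,4-addition sequences on enones and Hayashi–Miyaura additions of arylboron reagents to α-methylene-γ-butyrolactones and 2-substituted acrylates. No ring is closed; the step forms the aryl–CH2 bond that unites the two halves and completes the carbon skeleton. The new stereocentre C3 is set under thermodynamic control by the existing C4 centre: DBU equilibrates the kinetic protonation mixture 35 through the lactone enolate to the trans-3,4-disubstituted lactone (3R,4R), while C4 (β to the carbonyl) cannot epimerise. The step needs site selectivity in the borylation, secured by the 1,2,3-substitution of ring B and by the bulky silyl ether and ortho substituents that flank every C–H of ring A, and 1,4-addition in preference to β-hydride elimination or boration of the enoate, secured by the aqueous medium and by using less than one equivalent of B2pin2 so that no diboron remains when 33 is added.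

Step 20
Reactants: 36 silylated coupled lactone
Product: 37 target ((3R,4R)-3-({3-[(1S,2S)-1,3-dihydroxy-1-(4-hydroxy-3-methoxyphenyl)propan-2-yl]-4-hydroxy-5-methoxyphenyl}methyl)-4-({(2S,3R)-2-(4-hydroxy-3-methoxyphenyl)-3-(hydroxymethyl)-7-methoxy-2,3-dihydro-1-benzofuran-5-yl}methyl)oxolan-2-one)
Conditions: Bu4NF, AcOH (1:1), THF, rt to 40 °C
Reagents that add atoms: none
Why: Acetic-acid-buffered fluoride cleaves the three aryl silyl ethers, the alkyl silyl ether and the silylene near neutrality, avoiding acid-induced closure of the freed ortho-phenol onto the benzylic alcohol and base-induced opening of the dihydrobenzofuran or lactone.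

**Compound list**

1 | 2-allyl-6-methoxyphenol | C=CCc1cccc(OC)c1O | starting material
2 | (2-allyl-6-methoxyphenoxy)triisopropylsilane | C=CCc1cccc(OC)c1O[Si](C(C)C)(C(C)C)C(C)C | intermediate
3 | 2-[3-methoxy-2-(triisopropylsilyloxy)phenyl]acetaldehyde | O=CCc1cccc(OC)c1O[Si](C(C)C)(C(C)C)C(C)C | intermediate (not isolated)
4 | 2-[3-methoxy-2-(triisopropylsilyloxy)phenyl]acetic acid | OC(=O)Cc1cccc(OC)c1O[Si](C(C)C)(C(C)C)C(C)C | intermediate
5 | (S)-4-benzyl-1,3-oxazolidin-2-one | O=C1N[C@@H](Cc2ccccc2)CO1 | starting material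
6 | mixed anhydride of 4 with pivalic acid | CC(C)(C)C(=O)OC(=O)Cc1cccc(OC)c1O[Si](C(C)C)(C(C)C)C(C)C | intermediate (not isolated)
7 | (S)-4-benzyl-3-{2-[3-methoxy-2-(triisopropylsilyloxy)phenyl]acetyl}-1,3-oxazolidin-2-one | O=C(Cc1cccc(OC)c1O[Si](C(C)C)(C(C)C)C(C)C)N1[C@@H](Cc2ccccc2)COC1=O | intermediate
8 | vanillin | COc1cc(C=O)ccc1O | starting material
9 | 3-methoxy-4-(triisopropylsilyloxy)benzaldehyde | COc1cc(C=O)ccc1O[Si](C(C)C)(C(C)C)C(C)C | intermediate
10 | O-trimethylsilyl ether of 11 | COc1cc([C@@H](O[Si](C)(C)C)[C@H](C(=O)N2[C@@H](Cc3ccccc3)COC2=O)c2cccc(OC)c2O[Si](C(C)C)(C(C)C)C(C)C)ccc1O[Si](C(C)C)(C(C)C)C(C)C | intermediate (not isolated)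
11 | (S)-4-benzyl-3-{(2R,3S)-3-hydroxy-3-[3-methoxy-4-(triisopropylsilyloxy)phenyl]-2-[3-methoxy-2-(triisopropylsilyloxy)phenyl]propanoyl}-1,3-oxazolidin-2-one | COc1cc([C@@H](O)[C@H](C(=O)N2[C@@H](Cc3ccccc3)COC2=O)c2cccc(OC)c2O[Si](C(C)C)(C(C)C)C(C)C)ccc1O[Si](C(C)C)(C(C)C)C(C)C | intermediate
12 | (1S,2S)-1-[3-methoxy-4-(triisopropylsilyloxy)phenyl]-2-[3-methoxy-2-(triisopropylsilyloxy)phenyl]propane-1,3-diol | COc1cc([C@@H](O)[C@H](CO)c2cccc(OC)c2O[Si](C(C)C)(C(C)C)C(C)C)ccc1O[Si](C(C)C)(C(C)C)C(C)C | intermediate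
13 | (4S,5S)-2,2-di-tert-butyl-4-[3-methoxy-4-(triisopropylsilyloxy)phenyl]-5-[3-methoxy-2-(triisopropylsilyloxy)phenyl]-1,3,2-dioxasilinane | COc1cc([C@H]2O[Si](C(C)(C)C)(C(C)(C)C)OC[C@@H]2c2cccc(OC)c2O[Si](C(C)C)(C(C)C)C(C)C)ccc1O[Si](C(C)C)(C(C)C)C(C)C | intermediate
14 | 2-allyl-4-bromo-6-methoxyphenol | C=CCc1cc(Br)cc(OC)c1O | intermediate
15 | 1-allyl-5-bromo-3-methoxy-2-(methoxymethoxy)benzene | C=CCc1cc(Br)cc(OC)c1OCOC | intermediate
16 | 2-[5-bromo-3-methoxy-2-(methoxymethoxy)phenyl]acetaldehyde | O=CCc1cc(Br)cc(OC)c1OCOC | intermediate (not isolated)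
17 | 2-[5-bromo-3-methoxy-2-(methoxymethoxy)phenyl]acetic acid | OC(=O)Cc1cc(Br)cc(OC)c1OCOC | intermediate
18 | (R)-4-benzyl-1,3-oxazolidin-2-one | O=C1N[C@H](Cc2ccccc2)CO1 | starting material
19 | mixed anhydride of 17 with pivalic acid | CC(C)(C)C(=O)OC(=O)Cc1cc(Br)cc(OC)c1OCOC | intermediate (not isolated)
20 | (R)-4-benzyl-3-{2-[5-bromo-3-methoxy-2-(methoxymethoxy)phenyl]acetyl}-1,3-oxazolidin-2-one | O=C(Cc1cc(Br)cc(OC)c1OCOC)N1[C@H](Cc2ccccc2)COC1=O | intermediate
21 | O-trimethylsilyl ether of 22 | COc1cc([C@H](O[Si](C)(C)C)[C@@H](C(=O)N2[C@H](Cc3ccccc3)COC2=O)c2cc(Br)cc(OC)c2OCOC)ccc1O[Si](C(C)C)(C(C)C)C(C)C | intermediate (not isolated)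
22 | (R)-4-benzyl-3-{(2S,3R)-2-[5-bromo-3-methoxy-2-(methoxymethoxy)phenyl]-3-hydroxy-3-[3-methoxy-4-(triisopropylsilyloxy)phenyl]propanoyl}-1,3-oxazolidin-2-one | COc1cc([C@H](O)[C@@H](C(=O)N2[C@H](Cc3ccccc3)COC2=O)c2cc(Br)cc(OC)c2OCOC)ccc1O[Si](C(C)C)(C(C)C)C(C)C | intermediate
23 | (1R,2R)-2-[5-bromo-3-methoxy-2-(methoxymethoxy)phenyl]-1-[3-methoxy-4-(triisopropylsilyloxy)phenyl]propane-1,3-diol | COc1cc([C@H](O)[C@@H](CO)c2cc(Br)cc(OC)c2OCOC)ccc1O[Si](C(C)C)(C(C)C)C(C)C | intermediate
24 | (1R,2R)-2-(5-bromo-2-hydroxy-3-methoxyphenyl)-1-[3-methoxy-4-(triisopropylsilyloxy)phenyl]propane-1,3-diol | COc1cc([C@H](O)[C@@H](CO)c2cc(Br)cc(OC)c2O)ccc1O[Si](C(C)C)(C(C)C)C(C)C | intermediate (not isolated)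
25 | {(2S,3R)-5-bromo-7-methoxy-2-[3-methoxy-4-(triisopropylsilyloxy)phenyl]-2,3-dihydro-1-benzofuran-3-yl}methanol | Brc1cc(OC)c2c(c1)[C@H](CO)[C@@H](c1ccc(O[Si](C(C)C)(C(C)C)C(C)C)c(OC)c1)O2 | intermediate
26 | tert-butyl({(2S,3R)-5-bromo-7-methoxy-2-[3-methoxy-4-(triisopropylsilyloxy)phenyl]-2,3-dihydro-1-benzofuran-3-yl}methoxy)dimethylsilane | Brc1cc(OC)c2c(c1)[C@H](CO[Si](C)(C)C(C)(C)C)[C@@H](c1ccc(O[Si](C(C)C)(C(C)C)C(C)C)c(OC)c1)O2 | intermediate
27 | (R)-epichlorohydrin | ClC[C@H]1CO1 | starting material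
28 | dibenzyl malonate | O=C(CC(=O)OCc1ccccc1)OCc1ccccc1 | starting material
29 | benzyl (1R,5R)-2-oxo-3-oxabicyclo[3.1.0]hexane-1-carboxylate | O=C1OC[C@@H]2C[C@]12C(=O)OCc1ccccc1 | intermediate
30 | arylmagnesium bromide from 26 (MgBr at benzofuran C5) | Br[Mg]c1cc(OC)c2c(c1)[C@H](CO[Si](C)(C)C(C)(C)C)[C@@H](c1ccc(O[Si](C(C)C)(C(C)C)C(C)C)c(OC)c1)O2 | intermediate (not isolated)
31 | benzyl (4R)-4-({(2S,3R)-3-{[(tert-butyldimethylsilyl)oxy]methyl}-7-methoxy-2-[3-methoxy-4-(triisopropylsilyloxy)phenyl]-2,3-dihydro-1-benzofuran-5-yl}methyl)-2-oxooxolane-3-carboxylate (C3 epimers, centre left undefined) | O=C1OC[C@H](Cc2cc(OC)c3c(c2)[C@H](CO[Si](C)(C)C(C)(C)C)[C@@H](c2ccc(O[Si](C(C)C)(C(C)C)C(C)C)c(OC)c2)O3)C1C(=O)OCc1ccccc1 | intermediate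
32 | (4R)-4-({(2S,3R)-3-{[(tert-butyldimethylsilyl)oxy]methyl}-7-methoxy-2-[3-methoxy-4-(triisopropylsilyloxy)phenyl]-2,3-dihydro-1-benzofuran-5-yl}methyl)-2-oxooxolane-3-carboxylic acid (C3 epimers) | O=C1OC[C@H](Cc2cc(OC)c3c(c2)[C@H](CO[Si](C)(C)C(C)(C)C)[C@@H](c2ccc(O[Si](C(C)C)(C(C)C)C(C)C)c(OC)c2)O3)C1C(=O)O | intermediate (not isolated)
33 | (4R)-4-({(2S,3R)-3-{[(tert-butyldimethylsilyl)oxy]methyl}-7-methoxy-2-[3-methoxy-4-(triisopropylsilyloxy)phenyl]-2,3-dihydro-1-benzofuran-5-yl}methyl)-3-methylideneoxolan-2-one | C=C1C(=O)OC[C@@H]1Cc1cc(OC)c2c(c1)[C@H](CO[Si](C)(C)C(C)(C)C)[C@@H](c1ccc(O[Si](C(C)C)(C(C)C)C(C)C)c(OC)c1)O2 | intermediate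
34 | pinacol boronate of 13 at C5 of ring B | COc1cc([C@H]2O[Si](C(C)(C)C)(C(C)(C)C)OC[C@@H]2c2cc(B3OC(C)(C)C(C)(C)O3)cc(OC)c2O[Si](C(C)C)(C(C)C)C(C)C)ccc1O[Si](C(C)C)(C(C)C)C(C)C | intermediate (not isolated)
35 | mixture of 36 and its lactone C3 epimer (C3 left undefined) | COc1cc([C@H]2O[Si](C(C)(C)C)(C(C)(C)C)OC[C@@H]2c2cc(CC3C(=O)OC[C@@H]3Cc3cc(OC)c4c(c3)[C@H](CO[Si](C)(C)C(C)(C)C)[C@@H](c3ccc(O[Si](C(C)C)(C(C)C)C(C)C)c(OC)c3)O4)cc(OC)c2O[Si](C(C)C)(C(C)C)C(C)C)ccc1O[Si](C(C)C)(C(C)C)C(C)C | intermediate (not isolated)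
36 | (3R,4R)-3-({3-[(4S,5S)-2,2-di-tert-butyl-4-[3-methoxy-4-(triisopropylsilyloxy)phenyl]-1,3,2-dioxasilinan-5-yl]-5-methoxy-4-(triisopropylsilyloxy)phenyl}methyl)-4-({(2S,3R)-3-{[(tert-butyldimethylsilyl)oxy]methyl}-7-methoxy-2-[3-methoxy-4-(triisopropylsilyloxy)phenyl]-2,3-dihydro-1-benzofuran-5-yl}methyl)oxolan-2-one | COc1cc([C@H]2O[Si](C(C)(C)C)(C(C)(C)C)OC[C@@H]2c2cc(C[C@H]3C(=O)OC[C@@H]3Cc3cc(OC)c4c(c3)[C@H](CO[Si](C)(C)C(C)(C)C)[C@@H](c3ccc(O[Si](C(C)C)(C(C)C)C(C)C)c(OC)c3)O4)cc(OC)c2O[Si](C(C)C)(C(C)C)C(C)C)ccc1O[Si](C(C)C)(C(C)C)C(C)C | intermediate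
37 | (3R,4R)-3-({3-[(1S,2S)-1,3-dihydroxy-1-(4-hydroxy-3-methoxyphenyl)propan-2-yl]-4-hydroxy-5-methoxyphenyl}methyl)-4-({(2S,3R)-2-(4-hydroxy-3-methoxyphenyl)-3-(hydroxymethyl)-7-methoxy-2,3-dihydro-1-benzofuran-5-yl}methyl)oxolan-2-one | COc1cc([C@@H](O)[C@H](CO)c2cc(C[C@H]3C(=O)OC[C@@H]3Cc3cc(OC)c4c(c3)[C@H](CO)[C@@H](c3ccc(O)c(OC)c3)O4)cc(OC)c2O)ccc1O | target

**Totals**

Total step count: 20. Longest linear sequence: 12 steps (steps 8–15 and 17–20, from 1).

**Steps most likely to fail**

1. Step 19. The borylation may stall or touch a second site (for example ortho to a methoxy group). Iridium or bipyridine residues may slow the rhodium cycle. The electron-rich boronate may protodeboronate, or the rhodium enolate may undergo β-hydride elimination instead of protonation. Fallback: it sets out from 13; the iridium borylation is run alone and 34 is isolated. Copper-mediated bromodeboronation (CuBr2, aqueous methanol, 80 °C) would give the ring B aryl bromide F1. LiCl-assisted magnesium insertion would give the arylmagnesium bromide F2, which is added to 33 under CuI catalysis at −40 °C (copper-catalysed conjugate addition) to give 35 after aqueous work-up. DBU in toluene then equilibrates 35, and the route is rejoined at 36.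

2. Step 14. Under acid the benzylic cation may fragment with loss of formaldehyde to a stilbene, be trapped by methanol, or close with incomplete trans selectivity; the aryl silyl ether may also be partly lost. Fallback: it sets out from 23. Selective silylation of the primary hydroxyl (t-BuMe2SiCl, imidazole) would give the mono-silyl ether F3. Non-protic MOM removal (Me3SiOTf, 2,2′-bipyridyl, CH2Cl2; then water) would give the free phenol F4. Mitsunobu etherification (PPh3, DIAD) would close the ring with inversion at the benzylic carbinol, which from the (1R,2R) series again gives the trans (2S,3R) ring. The route is rejoined at 26.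

3. Step 18. The acid may decarboxylate before the Mannich reaction, the exocyclic double bond may migrate into the ring (which would also erase C4), or diethylamine may add to the enoate. Fallback: it sets out from 31. Hydrogenolysis as before gives 32, which is decarboxylated by heating in toluene to the monosubstituted lactone F5. Claisen formylation (NaH, HCO2Et) would give the sodium hydroxymethylene-lactone enolate F6. Paraformaldehyde in refluxing THF (aldol addition, formyl transfer, loss of formate) would then give the α-methylene lactone, and the route is rejoined at 33.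

**Further compounds**

F1 | step 19 | (4S,5S)-5-[5-bromo-3-methoxy-2-(triisopropylsilyloxy)phenyl]-2,2-di-tert-butyl-4-[3-methoxy-4-(triisopropylsilyloxy)phenyl]-1,3,2-dioxasilinane | COc1cc([C@H]2O[Si](C(C)(C)C)(C(C)(C)C)OC[C@@H]2c2cc(Br)cc(OC)c2O[Si](C(C)C)(C(C)C)C(C)C)ccc1O[Si](C(C)C)(C(C)C)C(C)C
F2 | step 19 | arylmagnesium bromide from F1 (MgBr at C5 of ring B) | COc1cc([C@H]2O[Si](C(C)(C)C)(C(C)(C)C)OC[C@@H]2c2cc([Mg]Br)cc(OC)c2O[Si](C(C)C)(C(C)C)C(C)C)ccc1O[Si](C(C)C)(C(C)C)C(C)C
F3 | step 14 | (1R,2R)-2-[5-bromo-3-methoxy-2-(methoxymethoxy)phenyl]-3-[(tert-butyldimethylsilyl)oxy]-1-[3-methoxy-4-(triisopropylsilyloxy)phenyl]propan-1-ol | COc1cc([C@H](O)[C@@H](CO[Si](C)(C)C(C)(C)C)c2cc(Br)cc(OC)c2OCOC)ccc1O[Si](C(C)C)(C(C)C)C(C)C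
F4 | step 14 | (1R,2R)-2-(5-bromo-2-hydroxy-3-methoxyphenyl)-3-[(tert-butyldimethylsilyl)oxy]-1-[3-methoxy-4-(triisopropylsilyloxy)phenyl]propan-1-ol | COc1cc([C@H](O)[C@@H](CO[Si](C)(C)C(C)(C)C)c2cc(Br)cc(OC)c2O)ccc1O[Si](C(C)C)(C(C)C)C(C)C
F5 | step 18 | (4R)-4-({(2S,3R)-3-{[(tert-butyldimethylsilyl)oxy]methyl}-7-methoxy-2-[3-methoxy-4-(triisopropylsilyloxy)phenyl]-2,3-dihydro-1-benzofuran-5-yl}methyl)oxolan-2-one | O=C1OC[C@H](Cc2cc(OC)c3c(c2)[C@H](CO[Si](C)(C)C(C)(C)C)[C@@H](c2ccc(O[Si](C(C)C)(C(C)C)C(C)C)c(OC)c2)O3)C1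
F6 | step 18 | sodium enolate of the 3-(hydroxymethylidene) derivative of F5 | [Na+].[O-]C=C1C(=O)OC[C@@H]1Cc1cc(OC)c2c(c1)[C@H](CO[Si](C)(C)C(C)(C)C)[C@@H](c1ccc(O[Si](C(C)C)(C(C)C)C(C)C)c(OC)c1)O2
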